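**Strategy**

Everything rests on disconnecting the C-2–C-3 bond of ring B, which turns the carbocycle into an isomeric enol lactone, a 3,3-disubstituted 6-(2-arylethyl)pyran-2,4-dione. In one operation Mg(OMe)2 opens that lactone and the side-chain methylene already bonded to the benzylic carbon of ring A closes onto the new methyl ester, creating ring B and the methylene bridge together. The step exploits the fact that, in the lactone, the ring oxygen sits on only one side of quaternary C-4, so C-3 and C-5 are differentiated and the C-4 configuration, set beforehand by asymmetric palladium-catalysed prenylation, is simply carried over. Butanoylation at C-6 and acetal removal complete the target.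

Key step: step 10

Sense of induction: whichever ligand antipode is found to deliver the (S)-pyrandione is used in step 9.

Assumption (drawing): the enolised triones are drawn as one tautomer and CIP descriptors refer to that drawing; the descriptor changes from S (17) to R (18, 19, 20) only through a change of substituent priorities, the spatial arrangement at the quaternary carbon being identical from 15 to 20.

**Route**

Step 1
Reactants: 1 phloroglucinol (benzene-1,3,5-triol); 2 hexanoyl chloride
Product: 3 1-(2,4,6-trihydroxyphenyl)hexan-1-one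
Conditions: AlCl3 (3.5 equiv), PhNO2–CH2Cl2, 0 to 50 °C; ice/dilute HCl
Reagents that add atoms: none
Why: Friedel–Crafts C-acylation of the electron-rich triol should stop after one acyl group because the aryl ketone deactivates the ring and all three ring positions are equivalent.

Step 2
Reactants: 3 1-(2,4,6-trihydroxyphenyl)hexan-1-one
Product: 4 1-(2,6-dihydroxy-4-methoxyphenyl)hexan-1-one
Conditions: Me2SO4 (1.0 equiv), K2CO3 (1.0 equiv), acetone, rt to 50 °C
Reagents that add atoms: dimethyl sulfate, COS(=O)(=O)OC
Why: Williamson-type O-methylation should take the para hydroxyl, the only one not hydrogen-bonded to the ketone and therefore the most acidic and most nucleophilic, while one equivalent of a hard methylating agent limits over- and C-methylation.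

Step 3
Reactants: 4 1-(2,6-dihydroxy-4-methoxyphenyl)hexan-1-one
Product: 6 3-hexanoyl-2,4-dihydroxy-6-methoxybenzaldehyde, via chloro(methoxy)methyl arene 5 (not isolated)
Conditions: Cl2CHOMe (1.2 equiv), TiCl4 (3 equiv), CH2Cl2, −10 to 0 °C; then ice-water
Reagents that add atoms: dichloromethyl methyl ether, COC(Cl)Cl; water, O
Why: Rieche formylation attacks one of the two equivalent free ring positions of the activated phenol, the α-chloro ether 5 is hydrolysed on work-up, and the first formyl group deactivates the ring against a second.

Step 4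
Reactants: 6 3-hexanoyl-2,4-dihydroxy-6-methoxybenzaldehyde
Product: 7 3-hexanoyl-6-methoxy-2,4-bis(methoxymethoxy)benzaldehyde
Conditions: NaH (2.3 equiv), MOMCl (2.5 equiv), DMF, 0 °C to rt
Reagents that add atoms: chloromethyl methyl ether, COCCl
Why: Williamson-type alkylation of the two sodium phenoxides should succeed because full deprotonation breaks the chelates to the carbonyl groups that would make amine-base conditions sluggish; both phenols must be masked for the carbanion and palladium steps.

Step 5
Reactants: 8 4-hydroxy-3,6-dimethylpyran-2-one; 7 3-hexanoyl-6-methoxy-2,4-bis(methoxymethoxy)benzaldehyde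
Product: 10 racemic 6-[2-[3-hexanoyl-6-methoxy-2,4-bis(methoxymethoxy)phenyl]-2-hydroxyethyl]-4-hydroxy-3-methylpyran-2-one, via dilithiated pyranone 9 (not isolated)
Conditions: LiN(iPr)2 (2.2 equiv), THF–DMPU, −78 to −30 °C; then 7, −78 °C; AcOH quench
Reagents that add atoms: none
Why: Aldol addition of the pyranone dianion occurs at its most basic site, the C-6 methyl carbanion, and the aldehyde should be attacked far faster than the hindered, doubly ortho-substituted hexanoyl ketone is enolised or attacked; the carbinol centre is formed racemic and is removed in step 6.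

Step 6
Reactants: 10 racemic aldol adduct
Product: 11 6-[(E)-2-[3-hexanoyl-6-methoxy-2,4-bis(methoxymethoxy)phenyl]ethenyl]-4-hydroxy-3-methylpyran-2-one
Conditions: PPTS (0.2 equiv), 4 Å molecular sieves, toluene, 80 °C
Reagents that add atoms: none
Why: Acid-catalysed E1 dehydration runs through a benzylic cation stabilised by three ortho/para oxygens and gives the conjugated, thermodynamically preferred E alkene; a weak acid in an aprotic solvent should leave the acetal ethers intact.

Step 7
Reactants: 11 E-styrylpyranone
Product: 12 6-[2-[3-hexanoyl-6-methoxy-2,4-bis(methoxymethoxy)phenyl]ethyl]-4-hydroxy-3-methylpyran-2-one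
Conditions: H2 (1 atm), 10% Pd/C, EtOAc, rt
Reagents that add atoms: none
Why: Heterogeneous catalytic hydrogenation should saturate the disubstituted styrenyl alkene selectively, the pseudo-aromatic 4-hydroxypyranone and the hindered aryl ketone being inert at one atmosphere; it is placed before prenylation so that no other alkene is present.

Step 8
Reactants: 13 3-methylbut-2-en-1-ol
Product: 14 tert-butyl 3-methylbut-2-enyl carbonate
Conditions: Boc2O (1.1 equiv), Bu4NHSO4 (cat.), 30% aq. NaOH, CH2Cl2, 0 °C to rt
Reagents that add atoms: di-tert-butyl dicarbonate, CC(C)(C)OC(=O)OC(=O)OC(C)(C)C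
Why: Phase-transfer alkoxycarbonylation of a primary allylic alcohol is a standard preparation of the carbonate electrophile for allylic alkylation.

Step 9
Reactants: 12 arylethyl hydroxypyranone; 14 tert-butyl 3-methylbut-2-enyl carbonate
Product: 15 (3S)-6-[2-[3-hexanoyl-6-methoxy-2,4-bis(methoxymethoxy)phenyl]ethyl]-3-methyl-3-(3-methylbut-2-enyl)pyran-2,4-dione
Conditions: Pd2(dba)3·CHCl3 (2.5 mol%), N,N'-(trans-cyclohexane-1,2-diyl)bis[2-(diphenylphosphanyl)benzamide] (7.5 mol%; ligand antipode chosen for the 3S product), CH2Cl2, rt
Reagents that add atoms: none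
Why: In this Tsuji–Trost asymmetric allylic alkylation, ionisation of the carbonate gives a π-prenyl palladium cation and tert-butoxide, which deprotonates the acidic pyranone; the enolate attacks through C-3 at the unsubstituted allyl terminus (the branched mode would join two quaternary carbons, and O-allylation is reversible under the catalyst), and the chiral pocket of the ligand differentiates the enantiotopic faces of the enolate to set the quaternary stereocentre.

Step 10
Reactants: 15 (3S)-pyran-2,4-dione
Product: 17 (4S)-2-[[3-hexanoyl-6-methoxy-2,4-bis(methoxymethoxy)phenyl]methyl]-3,5-dihydroxy-4-methyl-4-(3-methylbut-2-enyl)cyclohexa-2,5-dien-1-one, via ring-opened methyl ester 16 (not isolated)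
Conditions: Mg(OMe)2 (4 equiv), MeOH, 65 °C; then cold 0.5 M aq. HCl, EtOAc
Reagents that add atoms: none
Why: Methoxide, delivered within a magnesium chelate, adds to the lactone carbonyl (more electrophilic than the ketone, which is part of a vinylogous ester) and the ring opens to the magnesium-chelated diketo ester 16; a second enolisation at the CH2 between the freed ketone and the benzylic carbon then attacks the methyl ester and expels methoxide, forming the C-2–C-3 bond of ring B. The closest known reaction type is the alkoxide-induced rearrangement of enol lactones to cyclohexane-1,3-diones (ring opening followed by intramolecular Claisen/Dieckmann condensation), established for 6-alkyl-4-hydroxypyran-2-ones. Ring B closes in a 6-(enolendo)-exo-trig mode, because the enolate double bond lies inside the forming ring. No stereocentre is created: the quaternary carbon (pyranone C-3, ring B C-4) has no α-hydrogen and takes no part in bond breaking, so its configuration is retained, the lactone carbonyl becoming C-3 and the ketone C-5. The step needs attack at the lactone carbonyl only and a single Claisen mode; the first is secured by the enol-ester character of that carbonyl, the second because the only other enolisable position, the CH2 between the two ketones, could close only a four-membered ring. The doubly enolised trione is drained as its magnesium salt, which drives the sequence and shields the product from retro-Claisen cleavage.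

Step 11
Reactants: 17 (4S)-dihydroxycyclohexadienone
Product: 19 (4R)-2-butanoyl-6-[[3-hexanoyl-6-methoxy-2,4-bis(methoxymethoxy)phenyl]methyl]-3,5-dihydroxy-4-methyl-4-(3-methylbut-2-enyl)cyclohexa-2,5-dien-1-one, via enol butanoate 18 (not isolated)
Conditions: butanoyl chloride (1.05 equiv), Et3N (2.5 equiv), CH2Cl2, 0 °C; then DMAP (0.3 equiv), rt
Reagents that add atoms: butanoyl chloride, CCCC(Cl)=O
Why: O-acylation of the vinylogous acid followed by DMAP-catalysed O-to-C acyl transfer (Steglich-type, as used for 2-acylcyclohexane-1,3-diones) should deliver the acyl group to C-6, the only ring carbon bearing hydrogen, where the enolised, hydrogen-bonded β-triketone is the thermodynamic sink; acylation at substituted C-2 would be reversible.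

Step 12
Reactants: 19 bis(methoxymethyl)-protected target
Product: 20 elaphopilosin B, (4R)-2-butanoyl-6-[(3-hexanoyl-2,4-dihydroxy-6-methoxyphenyl)methyl]-3,5-dihydroxy-4-methyl-4-(3-methylbut-2-enyl)cyclohexa-2,5-dien-1-one
Conditions: 3 M aq. HCl–MeOH (1:10), rt to 40 °C
Reagents that add atoms: none
Why: Acid-catalysed acetal exchange with methanol removes both methoxymethyl ethers, which flank the hexanoyl ketone and are cleaved readily, under conditions dilute enough that the prenyl group should not cyclise onto the neighbouring enol; the quaternary centre is untouched.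

**Compound list**

1 | phloroglucinol | Oc1cc(O)cc(O)c1 | starting material
2 | hexanoyl chloride | CCCCCC(Cl)=O | starting material
3 | 1-(2,4,6-trihydroxyphenyl)hexan-1-one | CCCCCC(=O)c1c(O)cc(O)cc1O | intermediate
4 | 1-(2,6-dihydroxy-4-methoxyphenyl)hexan-1-one | CCCCCC(=O)c1c(O)cc(OC)cc1O | intermediate
5 | 1-[3-[chloro(methoxy)methyl]-2,6-dihydroxy-4-methoxyphenyl]hexan-1-one (not isolated) | CCCCCC(=O)c1c(O)cc(OC)c(C(Cl)OC)c1O | intermediate
6 | 3-hexanoyl-2,4-dihydroxy-6-methoxybenzaldehyde | CCCCCC(=O)c1c(O)cc(OC)c(C=O)c1O | intermediate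
7 | 3-hexanoyl-6-methoxy-2,4-bis(methoxymethoxy)benzaldehyde | CCCCCC(=O)c1c(OCOC)cc(OC)c(C=O)c1OCOC | intermediate
8 | 4-hydroxy-3,6-dimethylpyran-2-one | CC1=CC(O)=C(C)C(=O)O1 | starting material
9 | dilithium dianion of 8 (O-4 and C-6 methyl; not isolated) | [Li+].[Li+].[CH2-]C1=CC([O-])=C(C)C(=O)O1 | intermediate
10 | racemic 6-[2-[3-hexanoyl-6-methoxy-2,4-bis(methoxymethoxy)phenyl]-2-hydroxyethyl]-4-hydroxy-3-methylpyran-2-one | CCCCCC(=O)c1c(OCOC)cc(OC)c(C(O)CC2=CC(O)=C(C)C(=O)O2)c1OCOC | intermediate
11 | 6-[(E)-2-[3-hexanoyl-6-methoxy-2,4-bis(methoxymethoxy)phenyl]ethenyl]-4-hydroxy-3-methylpyran-2-one | CCCCCC(=O)c1c(OCOC)cc(OC)c(/C=C/C2=CC(O)=C(C)C(=O)O2)c1OCOC | intermediate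
12 | 6-[2-[3-hexanoyl-6-methoxy-2,4-bis(methoxymethoxy)phenyl]ethyl]-4-hydroxy-3-methylpyran-2-one | CCCCCC(=O)c1c(OCOC)cc(OC)c(CCC2=CC(O)=C(C)C(=O)O2)c1OCOC | intermediate
13 | 3-methylbut-2-en-1-ol | CC(C)=CCO | starting material
14 | tert-butyl 3-methylbut-2-enyl carbonate | CC(C)=CCOC(=O)OC(C)(C)C | intermediate
15 | (3S)-6-[2-[3-hexanoyl-6-methoxy-2,4-bis(methoxymethoxy)phenyl]ethyl]-3-methyl-3-(3-methylbut-2-enyl)pyran-2,4-dione | CCCCCC(=O)c1c(OCOC)cc(OC)c(CCC2=CC(=O)[C@](C)(CC=C(C)C)C(=O)O2)c1OCOC | intermediate
16 | methyl (2S)-7-[3-hexanoyl-6-methoxy-2,4-bis(methoxymethoxy)phenyl]-2-methyl-2-(3-methylbut-2-enyl)-3,5-dioxoheptanoate (magnesium chelate in the flask; not isolated) | CCCCCC(=O)c1c(OCOC)cc(OC)c(CCC(=O)CC(=O)[C@](C)(CC=C(C)C)C(=O)OC)c1OCOC | intermediate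
17 | (4S)-2-[[3-hexanoyl-6-methoxy-2,4-bis(methoxymethoxy)phenyl]methyl]-3,5-dihydroxy-4-methyl-4-(3-methylbut-2-enyl)cyclohexa-2,5-dien-1-one | CCCCCC(=O)c1c(OCOC)cc(OC)c(CC2=C(O)[C@@](C)(CC=C(C)C)C(O)=CC2=O)c1OCOC | intermediate
18 | [(6R)-4-[[3-hexanoyl-6-methoxy-2,4-bis(methoxymethoxy)phenyl]methyl]-5-hydroxy-6-methyl-6-(3-methylbut-2-enyl)-3-oxocyclohexa-1,4-dien-1-yl] butanoate (enol ester drawn at the oxygen next to C-6; not isolated) | CCCCCC(=O)c1c(OCOC)cc(OC)c(CC2=C(O)[C@@](C)(CC=C(C)C)C(OC(=O)CCC)=CC2=O)c1OCOC | intermediate
19 | (4R)-2-butanoyl-6-[[3-hexanoyl-6-methoxy-2,4-bis(methoxymethoxy)phenyl]methyl]-3,5-dihydroxy-4-methyl-4-(3-methylbut-2-enyl)cyclohexa-2,5-dien-1-one | CCCCCC(=O)c1c(OCOC)cc(OC)c(CC2=C(O)[C@@](C)(CC=C(C)C)C(O)=C(C(=O)CCC)C2=O)c1OCOC | intermediate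
20 | elaphopilosin B, (4R)-2-butanoyl-6-[(3-hexanoyl-2,4-dihydroxy-6-methoxyphenyl)methyl]-3,5-dihydroxy-4-methyl-4-(3-methylbut-2-enyl)cyclohexa-2,5-dien-1-one | CCCCCC(=O)c1c(O)cc(OC)c(CC2=C(O)[C@@](C)(CC=C(C)C)C(O)=C(C(=O)CCC)C2=O)c1O | target

**Step count**

Total steps: 12. Longest linear sequence: 11 steps (steps 1 to 7 and 9 to 12, from phloroglucinol); step 8 is a one-step side branch.

**Steps most likely to fail**

Step 10. Methoxide may add in conjugate fashion to the enol-ether carbon of the lactone and cleave the ring to a carboxylate that cannot cyclise. Alternatively, the opened, non-enolisable keto ester may fragment by retro-Claisen attack of alkoxide before the second enolisation takes place. The fallback sets out from 15 and comes back at 17 by splitting the one-pot process into two operations with no free nucleophilic alkoxide in the ring-closing stage. Opening of 15 with CF3CH2OH and catalytic NaOCH2CF3 in THF at 0 °C should give the isolable 2,2,2-trifluoroethyl (2S)-7-[3-hexanoyl-6-methoxy-2,4-bis(methoxymethoxy)phenyl]-2-methyl-2-(3-methylbut-2-enyl)-3,5-dioxoheptanoate F1. Treatment with LiN(SiMe3)2 (3.2 equiv) in THF at −78 to 0 °C then generates the diketone polyanion, whose terminal carbanion acylates the activated ester in a Dieckmann-type closure; mild acidic work-up gives 17.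

Step 9. Enantiofacial discrimination may be weak, because the two groups flanking the nucleophilic carbon (lactone carbonyl and enolate oxygen) are of similar size; branched (reverse-prenyl) or O-allylated material may also persist. The fallback sets out from 12 and comes back at 15 by resolution instead of asymmetric catalysis. Allylation of 12 with 14 and the achiral catalyst Pd(PPh3)4 in THF at rt should give racemic 6-[2-[3-hexanoyl-6-methoxy-2,4-bis(methoxymethoxy)phenyl]ethyl]-3-methyl-3-(3-methylbut-2-enyl)pyran-2,4-dione F2. The enantiomers are then separated by preparative chromatography on a chiral stationary phase, and the (S) antipode is 15.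

Step 6. The acid needed for dehydration may also strip the acetal ethers or start cationic oligomerisation of the electron-rich styrene. The fallback sets out from 7 and comes back at 12, replacing steps 5 to 7 by an alkylation that needs neither acid nor hydrogen. NaBH4 in MeOH–THF at 0 °C should reduce the aldehyde of 7 much faster than the buttressed aryl ketone, giving 1-[3-(hydroxymethyl)-4-methoxy-2,6-bis(methoxymethoxy)phenyl]hexan-1-one F3. An Appel reaction (CBr4, PPh3, CH2Cl2, 0 °C) converts it into 1-[3-(bromomethyl)-4-methoxy-2,6-bis(methoxymethoxy)phenyl]hexan-1-one F4, used crude. Alkylation of the dilithiated pyranone 9 at its terminal carbanion (THF–DMPU, −78 °C, AcOH quench) gives 12 directly.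

**Further compounds**

F1 | step 10 | 2,2,2-trifluoroethyl (2S)-7-[3-hexanoyl-6-methoxy-2,4-bis(methoxymethoxy)phenyl]-2-methyl-2-(3-methylbut-2-enyl)-3,5-dioxoheptanoate | CCCCCC(=O)c1c(OCOC)cc(OC)c(CCC(=O)CC(=O)[C@](C)(CC=C(C)C)C(=O)OCC(F)(F)F)c1OCOC
F2 | step 9 | racemic 6-[2-[3-hexanoyl-6-methoxy-2,4-bis(methoxymethoxy)phenyl]ethyl]-3-methyl-3-(3-methylbut-2-enyl)pyran-2,4-dione | CCCCCC(=O)c1c(OCOC)cc(OC)c(CCC2=CC(=O)C(C)(CC=C(C)C)C(=O)O2)c1OCOC
F3 | step 6 | 1-[3-(hydroxymethyl)-4-methoxy-2,6-bis(methoxymethoxy)phenyl]hexan-1-one | CCCCCC(=O)c1c(OCOC)cc(OC)c(CO)c1OCOC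
F4 | step 6 | 1-[3-(bromomethyl)-4-methoxy-2,6-bis(methoxymethoxy)phenyl]hexan-1-one | CCCCCC(=O)c1c(OCOC)cc(OC)c(CBr)c1OCOC
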